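**Plan**

- Rings are lettered A to F from the 2,4,6-trihydroxyphenyl end. The oxygen between rings E and F sits on a ring E carbon whose neighbour carries OH and on a ring F carbon whose neighbour carries H. A C(=O)–O bridge between these two neighbours (carbonyl on ring F, oxygen on ring E) would make a seven-membered dibenzodioxepinone. The pairs C/D and A/B show the same pattern.
- First cuts: the two linking ethers, each at the ring D or ring B carbon that lies between an aryloxy carbon and a hydroxyl carbon. This leaves three copies of one two-ring unit, 3,5-dimethoxy-4-(3,4,5-trimethoxyphenoxy)benzaldehyde, whose formyl group is a latent phenol oxygen.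
- Second cut: the bond from the ring E carbon to the E–F ether oxygen, after CO2 is put back as an ester tether. The pieces are 4-bromo-3-hydroxy-5-methoxybenzaldehyde and 6-hydroxy-2,3,4-trimethoxybenzoic acid.
- Forward: esterify, close the lactone with copper (the only ring formed), then open, methylate and decarboxylate to the unit. One part becomes a phenol by Baeyer–Villiger oxidation and the rest is iodinated on its trimethoxyphenoxy ring. Two rounds of Ullmann coupling and Baeyer–Villiger oxidation grow EF to CDEF to ABCDEF, and BBr3 frees the hydroxyls.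
- The target has no stereocentre and no axis of lasting configuration, so no stereocontrol is needed.

Key step: step 5

Assumption: the five diaryl ether axes rotate freely, so the target is one achiral compound. Compounds 1 and 4 are taken as purchasable.

**Step 1**
Reactants: 1 3,4,5-trimethoxyphenol
Product: 2 6-hydroxy-2,3,4-trimethoxybenzaldehyde
Conditions: MgCl2, Et3N, (CH2O)n, MeCN, reflux; 1 M HCl
Reagents that add atoms: paraformaldehyde (as formaldehyde), C=O
Why: Casnati–Skattebøl ortho-formylation, in which the magnesium phenoxide delivers formaldehyde only next to the phenol oxygen, the two such carbons of 1 are equivalent, and a second formaldehyde accepts hydride to raise the benzylic alkoxide to the aldehyde.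

**Step 2**
Reactants: 2 6-hydroxy-2,3,4-trimethoxybenzaldehyde
Product: 3 6-hydroxy-2,3,4-trimethoxybenzoic acid
Conditions: NaClO2, NaH2PO4, 2-methyl-2-butene (large excess), t-BuOH/H2O, 0 °C to rt; acidify cold and use at once
Reagents that add atoms: sodium chlorite, [Na+].[O-]Cl=O
Why: Pinnick oxidation converts salicylaldehydes to salicylic acids without touching the free phenol, and the alkene scavenger removes HOCl before it can chlorinate the one free ring carbon.

**Step 3**
Reactants: 4 4-bromo-3,5-dimethoxybenzaldehyde
Product: 5 4-bromo-3-hydroxy-5-methoxybenzaldehyde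
Conditions: BBr3 (1.1 equiv), CH2Cl2, −78 to 0 °C; H2O
Reagents that add atoms: none
Why: Lewis-acid aryl methyl ether cleavage with limiting BBr3, in which the two methoxy groups are equivalent so only one monophenol can form, the bromine already lies between the two oxygens, and unreacted 4 and any diol are removed by extraction with base.

**Step 4**
Reactants: 3 6-hydroxy-2,3,4-trimethoxybenzoic acid; 5 4-bromo-3-hydroxy-5-methoxybenzaldehyde
Product: 6 2-bromo-5-formyl-3-methoxyphenyl 6-hydroxy-2,3,4-trimethoxybenzoate
Conditions: (CF3CO)2O, toluene, 0 °C to rt; aq. NaHCO3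
Reagents that add atoms: none
Why: Depside-type esterification with trifluoroacetic anhydride activates hindered, electron-rich benzoic acids strongly enough to acylate acceptor-substituted phenols, while the ortho hydroxyl of 3 is held in a hydrogen bond to the carbonyl and does not compete.

**Step 5**
Reactants: 6 2-bromo-5-formyl-3-methoxyphenyl 6-hydroxy-2,3,4-trimethoxybenzoate
Product: 7 1,2,3,6-tetramethoxy-11-oxo-11H-dibenzo[b,e][1,4]dioxepine-8-carbaldehyde (depsidone of rings E and F)
Conditions: CuI (20 mol %), 1,10-phenanthroline (40 mol %), Cs2CO3 (1.5 equiv), 4 Å MS, dioxane (0.01 M), 90 °C, Ar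
Reagents that add atoms: none
Why: Cs2CO3 deprotonates the ring F hydroxyl, CuI binds the phenoxide, monovalent copper inserts into the ring E C–Br bond to give an eight-membered cupracycle of trivalent copper, and reductive elimination forms the bond from that ring E carbon to the ether oxygen. The closest known reaction type is the intramolecular Ullmann diaryl ether synthesis, which has been used to close depsidones from 2-halophenyl salicylates. The seven-membered dibenzodioxepinone closes by ipso attack of the tethered oxygen on the aryl carbon, with bromide leaving outside the new ring, and no stereocentre arises. Closure must outrun intermolecular etherification, which the tether and high dilution favour, and it must outrun ester cleavage, which is slowed by a carbonyl shielded between a methoxy carbon and the phenoxide carbon and by dry carbonate over sieves. The formyl group para to bromine lowers the barrier at that carbon alone, whereas the ester-bearing ring E carbon is meta to it, so a Smiles-type attack there gains no activation.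

**Step 6**
Reactants: 7 depsidone of rings E and F
Product: 9 6-(4-formyl-2,6-dimethoxyphenoxy)-2,3,4-trimethoxybenzoic acid, via hydroxy acid disodium salt 8 (not isolated)
Conditions: 2 M NaOH, THF, 40 °C, N2; then Me2SO4, rt; then 1 M HCl, 0 °C
Reagents that add atoms: sodium hydroxide, [Na+].[OH-]; dimethyl sulfate, COS(=O)(=O)OC
Why: Saponification of the aryl lactone followed by O-methylation in aqueous alkali, in which dimethyl sulfate alkylates the freed phenoxide, the hydrated and doubly flanked carboxylate stays as its salt, and a non-enolisable aldehyde tolerates the medium as in the classical methylation of vanillin.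

**Step 7**
Reactants: 9 6-(4-formyl-2,6-dimethoxyphenoxy)-2,3,4-trimethoxybenzoic acid
Product: 10 3,5-dimethoxy-4-(3,4,5-trimethoxyphenoxy)benzaldehyde (the two-ring unit)
Conditions: Cu2O (10 mol %), 1,10-phenanthroline (20 mol %), NMP/quinoline 3:1, 160 °C
Reagents that add atoms: none
Why: Copper-catalysed protodecarboxylation, the modern form of the copper/quinoline treatment of depsidone-derived acids, should be easy because the carboxyl carbon lies between an aryloxy carbon and a methoxy carbon and para to a third oxygen, and the basic medium avoids acid-catalysed condensation of the aldehyde with the electron-rich ring.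

**Step 8** (one third of 10)
Reactants: 10 3,5-dimethoxy-4-(3,4,5-trimethoxyphenoxy)benzaldehyde
Product: 12 3,5-dimethoxy-4-(3,4,5-trimethoxyphenoxy)phenol, via aryl formate 11 (not isolated)
Conditions: mCPBA, CH2Cl2, rt; aq. Na2SO3/NaHCO3 wash; then K2CO3 (cat.), MeOH, rt
Reagents that add atoms: mCPBA, OOC(=O)c1cccc(Cl)c1
Why: Baeyer–Villiger oxidation of an oxygenated benzaldehyde, in which the ring with oxygen para to the formyl group migrates as 3,4,5-trimethoxybenzaldehyde does on its way to the phenol, and the formate protects the new phenol from the peracid until mild methanolysis.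

**Step 9** (two thirds of 10)
Reactants: 10 3,5-dimethoxy-4-(3,4,5-trimethoxyphenoxy)benzaldehyde
Product: 13 4-(2-iodo-3,4,5-trimethoxyphenoxy)-3,5-dimethoxybenzaldehyde
Conditions: NIS (1.0 equiv), CF3CO2H (cat.), MeCN, 0 °C to rt
Reagents that add atoms: N-iodosuccinimide, O=C1CCC(=O)N1I
Why: Electrophilic aromatic iodination, in which the formyl group deactivates its own ring, the two equivalent free carbons of the other ring each have oxygen ortho, ortho and para, and one equivalent of NIS should therefore give a single monoiodide next to the ether oxygen.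

**Step 10**
Reactants: 12 3,5-dimethoxy-4-(3,4,5-trimethoxyphenoxy)phenol; 13 4-(2-iodo-3,4,5-trimethoxyphenoxy)-3,5-dimethoxybenzaldehyde
Product: 14 four-ring aldehyde 4-{2-[3,5-dimethoxy-4-(3,4,5-trimethoxyphenoxy)phenoxy]-3,4,5-trimethoxyphenoxy}-3,5-dimethoxybenzaldehyde (rings C to F)
Conditions: CuI (20 mol %), picolinic acid (40 mol %), K3PO4 (2 equiv), DMSO, 100 °C, Ar
Reagents that add atoms: none
Why: Ligand-accelerated Ullmann diaryl ether synthesis, in which the phenol of 12 is electron-rich with both ortho carbons free, iodide is the most reactive halide towards copper, picolinic acid suits ortho-substituted partners, and coupling of 2-halo-1,3-dialkoxybenzenes with dimethoxyphenols is the classical entry to methylated phlorethols.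

**Step 11**
Reactants: 14 four-ring aldehyde
Product: 16 four-ring phenol 4-{2-[3,5-dimethoxy-4-(3,4,5-trimethoxyphenoxy)phenoxy]-3,4,5-trimethoxyphenoxy}-3,5-dimethoxyphenol, via four-ring formate 15 (not isolated)
Conditions: mCPBA, CH2Cl2, rt; aq. Na2SO3/NaHCO3 wash; then K2CO3 (cat.), MeOH, rt
Reagents that add atoms: mCPBA, OOC(=O)c1cccc(Cl)c1
Why: The same Baeyer–Villiger oxidation and formate methanolysis as in step 8, on a formyl ring with the identical substitution pattern.

**Step 12**
Reactants: 16 four-ring phenol; 13 4-(2-iodo-3,4,5-trimethoxyphenoxy)-3,5-dimethoxybenzaldehyde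
Product: 17 six-ring aldehyde 4-(2-{4-[2-(3,5-dimethoxy-4-(3,4,5-trimethoxyphenoxy)phenoxy)-3,4,5-trimethoxyphenoxy]-3,5-dimethoxyphenoxy}-3,4,5-trimethoxyphenoxy)-3,5-dimethoxybenzaldehyde
Conditions: CuI (20 mol %), picolinic acid (40 mol %), K3PO4 (2 equiv), DMSO, 100 °C, Ar
Reagents that add atoms: none
Why: A second Ullmann diaryl ether synthesis whose reacting termini are the same as in step 10, the iodinated ring of 13 now becoming ring B and its formyl ring becoming ring A.

**Step 13**
Reactants: 17 six-ring aldehyde
Product: 19 six-ring phenol (pentadecamethyl ether of the target; free OH on ring A para to its ether oxygen), via six-ring formate 18 (not isolated)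
Conditions: mCPBA, CH2Cl2, rt; aq. Na2SO3/NaHCO3 wash; then K2CO3 (cat.), MeOH, rt
Reagents that add atoms: mCPBA, OOC(=O)c1cccc(Cl)c1
Why: A third Baeyer–Villiger oxidation and formate methanolysis, which turns the last formyl carbon into the para hydroxyl of ring A.

**Step 14**
Reactants: 19 six-ring phenol
Product: 20 CNP0218077.0
Conditions: BBr3 (excess, about 3 equiv per OMe), CH2Cl2, −78 °C to rt, Ar; degassed H2O, 0 °C
Reagents that add atoms: none
Why: Exhaustive aryl methyl ether cleavage with BBr3 leaves diaryl ether bonds intact and is assisted on the contiguous trimethoxy rings by cyclic borate formation.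

**Compound list**

1 | 3,4,5-trimethoxyphenol | COc1cc(O)cc(OC)c1OC | starting material
2 | 6-hydroxy-2,3,4-trimethoxybenzaldehyde | COc1cc(O)c(C=O)c(OC)c1OC | intermediate
3 | 6-hydroxy-2,3,4-trimethoxybenzoic acid | COc1cc(O)c(C(=O)O)c(OC)c1OC | intermediate
4 | 4-bromo-3,5-dimethoxybenzaldehyde | COc1cc(C=O)cc(OC)c1Br | starting material
5 | 4-bromo-3-hydroxy-5-methoxybenzaldehyde | COc1cc(C=O)cc(O)c1Br | intermediate
6 | 2-bromo-5-formyl-3-methoxyphenyl 6-hydroxy-2,3,4-trimethoxybenzoate | COc1cc(O)c(C(=O)Oc2cc(C=O)cc(OC)c2Br)c(OC)c1OC | intermediate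
7 | 1,2,3,6-tetramethoxy-11-oxo-11H-dibenzo[b,e][1,4]dioxepine-8-carbaldehyde | COc1cc2c(c(OC)c1OC)C(=O)Oc1cc(C=O)cc(OC)c1O2 | intermediate
8 | disodium salt of 6-(4-formyl-2-hydroxy-6-methoxyphenoxy)-2,3,4-trimethoxybenzoic acid | COc1cc(Oc2c([O-])cc(C=O)cc2OC)c(C(=O)[O-])c(OC)c1OC.[Na+].[Na+] | intermediate
9 | 6-(4-formyl-2,6-dimethoxyphenoxy)-2,3,4-trimethoxybenzoic acid | COc1cc(Oc2c(OC)cc(C=O)cc2OC)c(C(=O)O)c(OC)c1OC | intermediate
10 | 3,5-dimethoxy-4-(3,4,5-trimethoxyphenoxy)benzaldehyde | COc1cc(Oc2c(OC)cc(C=O)cc2OC)cc(OC)c1OC | intermediate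
11 | 3,5-dimethoxy-4-(3,4,5-trimethoxyphenoxy)phenyl formate | COc1cc(Oc2c(OC)cc(OC=O)cc2OC)cc(OC)c1OC | intermediate
12 | 3,5-dimethoxy-4-(3,4,5-trimethoxyphenoxy)phenol | COc1cc(Oc2c(OC)cc(O)cc2OC)cc(OC)c1OC | intermediate
13 | 4-(2-iodo-3,4,5-trimethoxyphenoxy)-3,5-dimethoxybenzaldehyde | COc1cc(Oc2c(OC)cc(C=O)cc2OC)c(I)c(OC)c1OC | intermediate
14 | four-ring aldehyde (rings C to F) | COc1cc(Oc2c(OC)cc(Oc3c(OC)c(OC)c(OC)cc3Oc3c(OC)cc(C=O)cc3OC)cc2OC)cc(OC)c1OC | intermediate
15 | four-ring formate | COc1cc(Oc2c(OC)cc(Oc3c(OC)c(OC)c(OC)cc3Oc3c(OC)cc(OC=O)cc3OC)cc2OC)cc(OC)c1OC | intermediate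
16 | four-ring phenol | COc1cc(Oc2c(OC)cc(Oc3c(OC)c(OC)c(OC)cc3Oc3c(OC)cc(O)cc3OC)cc2OC)cc(OC)c1OC | intermediate
17 | six-ring aldehyde | COc1cc(Oc2c(OC)cc(Oc3c(OC)c(OC)c(OC)cc3Oc3c(OC)cc(Oc4c(OC)c(OC)c(OC)cc4Oc4c(OC)cc(C=O)cc4OC)cc3OC)cc2OC)cc(OC)c1OC | intermediate
18 | six-ring formate | COc1cc(Oc2c(OC)cc(Oc3c(OC)c(OC)c(OC)cc3Oc3c(OC)cc(Oc4c(OC)c(OC)c(OC)cc4Oc4c(OC)cc(OC=O)cc4OC)cc3OC)cc2OC)cc(OC)c1OC | intermediate
19 | six-ring phenol (pentadecamethyl ether of the target) | COc1cc(Oc2c(OC)cc(Oc3c(OC)c(OC)c(OC)cc3Oc3c(OC)cc(Oc4c(OC)c(OC)c(OC)cc4Oc4c(OC)cc(O)cc4OC)cc3OC)cc2OC)cc(OC)c1OC | intermediate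
20 | CNP0218077.0 | Oc1cc(O)c(Oc2cc(O)c(O)c(O)c2Oc2cc(O)c(Oc3cc(O)c(O)c(O)c3Oc3cc(O)c(Oc4cc(O)c(O)c(O)c4)c(O)c3)c(O)c2)c(O)c1 | target

**Step count**

Total step count: 14.
Longest linear sequence: 12 steps (1, 2, 4, 5, 6, 7, 8, 10, 11, 12, 13, 14).

**Steps most likely to fail**

**Step 10.**
- What may go wrong: copper may insert only slowly into a C–I bond flanked by a methoxy group and a bulky aryloxy group. Protodeiodination of the halide and oxidative decay of the phenoxide could then overtake ether formation. Step 12 repeats this coupling, so step 10 is the test case.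
- Fallback: reverse the roles, so that the hindered ring supplies the oxygen and the bond forms at the ring E carbon flanked by two hydrogens. It sets out from 13 and 12.
- Hydroxylation of 13 with zerovalent palladium (Pd2(dba)3, tBuXPhos, KOH, dioxane/H2O, 80 °C) should give 4-(2-hydroxy-3,4,5-trimethoxyphenoxy)-3,5-dimethoxybenzaldehyde F1.
- Treating 12 with Tf2O and pyridine in CH2Cl2 at 0 °C should give 3,5-dimethoxy-4-(3,4,5-trimethoxyphenoxy)phenyl trifluoromethanesulfonate F2.
- Miyaura borylation of F2 (PdCl2(dppf), B2pin2, KOAc, dioxane, 90 °C) should give 2-[3,5-dimethoxy-4-(3,4,5-trimethoxyphenoxy)phenyl]-4,4,5,5-tetramethyl-1,3,2-dioxaborolane F3.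
- Chan–Lam coupling of F1 with F3 (Cu(OAc)2, pyridine, 4 Å MS, air, CH2Cl2, rt) accepts doubly ortho-substituted phenols and comes back to the route at 14.

**Step 5.**
- What may go wrong: carbonate or trace water may cleave the activated aryl ester, or intermolecular etherification may give oligomers. Both could win because closure must pass through the less populated ester conformer that a seven-membered lactone demands.
- Fallback: give up the tether. It sets out from 1 and 4, which are joined directly by an untethered Ullmann etherification (CuI 1 equiv, 2,2,6,6-tetramethylheptane-3,5-dione, Cs2CO3, NMP, 120 °C). The para formyl group still assists the substitution.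
- The cost is a bimolecular attack on a carbon between two methoxy groups, so stoichiometric copper and higher temperature are expected.
- The detour comes back at 10 and makes no compound outside the list (entry F0).

**Step 14.**
- What may go wrong: cleavage of the fifteen ethers may stop short and leave partly methylated material that cannot be separated from the free polyphenol. The pyrogallol rings may also oxidise in air during aqueous isolation.
- Fallback: isolate through a derivative. It sets out from 19, which is treated with BBr3 as before, quenched with methanol and evaporated.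
- The crude polyphenol is acetylated at once (Ac2O, pyridine, rt) to the hexadecaacetate of the target F4, which can be chromatographed and crystallised free of under-cleaved material.
- Acid methanolysis of F4 (AcCl cat., degassed MeOH, 40 °C, Ar) followed by evaporation needs no aqueous work-up and comes back at 20.

**Further compounds**

F1 | step 10 | 4-(2-hydroxy-3,4,5-trimethoxyphenoxy)-3,5-dimethoxybenzaldehyde | COc1cc(Oc2c(OC)cc(C=O)cc2OC)c(O)c(OC)c1OC
F2 | step 10 | 3,5-dimethoxy-4-(3,4,5-trimethoxyphenoxy)phenyl trifluoromethanesulfonate | COc1cc(Oc2c(OC)cc(OS(=O)(=O)C(F)(F)F)cc2OC)cc(OC)c1OC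
F3 | step 10 | 2-[3,5-dimethoxy-4-(3,4,5-trimethoxyphenoxy)phenyl]-4,4,5,5-tetramethyl-1,3,2-dioxaborolane | COc1cc(Oc2c(OC)cc(B3OC(C)(C)C(C)(C)O3)cc2OC)cc(OC)c1OC
F0 | step 5 | none | none
F4 | step 14 | hexadecaacetate of the target | CC(=O)Oc1cc(OC(C)=O)c(Oc2cc(OC(C)=O)c(OC(C)=O)c(OC(C)=O)c2Oc2cc(OC(C)=O)c(Oc3cc(OC(C)=O)c(OC(C)=O)c(OC(C)=O)c3Oc3cc(OC(C)=O)c(Oc4cc(OC(C)=O)c(OC(C)=O)c(OC(C)=O)c4)c(OC(C)=O)c3)c(OC(C)=O)c2)c(OC(C)=O)c1
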